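**Plan**

1. Numbering (drimane type): ring A = C1–C5 + C10, ring B = C5–C10; C4 bears the exocyclic CH2, C10 the angular methyl, C9 a methyl and the benzylic carbon C11. The target is the trans-decalin with 5α-H and 8β-, 9β-, 10β-methyl groups (5S,8S,9R,10S). Cuts: C4=CH2 and C8–CH3 (each from a ketone), C9–C11 (aldol), C9–CH3 (from C9=CH2), C3 (inserted carbon), C4–C5 (benzoin), C1–C10 (Michael).
2. Forward: ring B is bought as 2-methylcyclohexane-1,3-dione. Michael addition to acrolein and an enantioselective carbene-catalysed benzoin close a five-membered ring C10–C1–C2–C4–C5 (C4 ketone, C5 carbinol). Insertion of C3 between C4 and C2 enlarges it to the six-membered ring A; the arene is joined last, at C9.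
3. Enabling feature: in the α-ketol, the future methylene carbon C4 is a carbonyl flanked by the fully substituted, oxygen-bearing ring-fusion carbon C5 and by the methylene C2. Only C2 can migrate, so the carbonyl stays at C4 next to C5; the C5 hydroxyl chelates the Lewis acid and singles out C4 over the C9 carbonyl.
4. Stereochemistry: C10 from the catalyst-controlled desymmetrizing benzoin; C5 by hydrogenation of the C5=C6 enone anti to the C10 methyl, before ring B is substituted; C9 by aldol of the regiodefined C8/C9 enolate anti to the axial C10 methyl; C8 by hydrogenation directed by the C11 hydroxyl on the α face.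
5. End game: radical removal of the C11 hydroxyl, ketal cleavage, non-basic methylenation of C4 (C5 is epimerizable), phenol release.

Key step: step 3

**Route**

Step 1
Reactants: 1 2-methylcyclohexane-1,3-dione; 2 acrolein (prop-2-enal)
Product: 3 2-methyl-2-(3-oxopropyl)cyclohexane-1,3-dione
Conditions: H2O, rt
Reagents that add atoms: none
Why: Michael addition of the enol of the 1,3-dione to acrolein forms the C10–C1 bond and the still prochiral quaternary carbon C10.

Step 2
Reactants: 3 2-methyl-2-(3-oxopropyl)cyclohexane-1,3-dione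
Product: 4 (3aS,7aR)-7a-hydroxy-3a-methylhexahydro-1H-indene-1,4(2H)-dione
Conditions: chiral aminoindanol-derived N-C6F5 triazolium tetrafluoroborate (10 mol %; the enantiomer that leads to the 3aS ketol), Et3N (10 mol %), CH2Cl2, rt
Reagents that add atoms: none
Why: Intramolecular crossed benzoin reaction in which the carbene-bound acyl-anion equivalent of the aldehyde carbon C4 adds 5-exo-trig to one of the two enantiotopic ring carbonyls, the chiral carbene choosing the carbonyl that makes C10 (S) and the ring constraint forcing the cis fusion (C5 hydroxyl syn to the C10 methyl).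

Step 3
Reactants: 4 (3aS,7aR)-7a-hydroxy-3a-methylhexahydro-1H-indene-1,4(2H)-dione
Product: 6 (4aS,8aR)-8a-hydroxy-4a-methyloctahydronaphthalene-1,5-dione, via α-silyl ketone 5 (not isolated)
Conditions: Me3SiCHN2 (1.2 equiv), Sc(OTf)3 (10 mol %), CH2Cl2, −45 → 0 °C; then 1 M HCl, THF, rt
Reagents that add atoms: (trimethylsilyl)diazomethane, C[Si](C)(C)C=[N+]=[N-]
Why: The oxophilic Sc(OTf)3 binds the C5 hydroxyl and the C4 carbonyl of 4 as a five-membered chelate, Me3SiCHN2 adds to the activated C4, and the β-oxido diazonium ion loses N2 with 1,2-shift of the methylene C2 from C4 to the diazo carbon, which becomes C3 of ring A (α-silyl ketone 5, protodesilylated on acidic work-up). The closest known reaction type is the Lewis-acid-promoted diazoalkane homologation of cyclic ketones (Tiffeneau–Demjanov-type ring expansion). No ring is closed in the cyclization sense: the five-membered ring C10–C1–C2–C4–C5 is enlarged to the six-membered ring A by insertion of one carbon, and the bicycle stays fused at C5–C10. No lasting stereocenter is created (the silyl-bearing C3 ends as CH2) and the migrating C2 is not stereogenic, so C5 and C10 pass through unchanged. The step needs chemoselectivity for C4 over the C9 carbonyl, secured by the chelating α-hydroxyl (C9 lies next to the quaternary C10 and cannot chelate), and regioselectivity for migration of C2 over C5, secured because C5 is fully substituted, oxygen-bearing and anti to the bulky silyl group in the adduct, so the carbonyl stays at C4 beside C5. The silyl group also guards against a second homologation until work-up.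

Step 4
Reactants: 6 (4aS,8aR)-8a-hydroxy-4a-methyloctahydronaphthalene-1,5-dione
Product: 7 (S)-4a-methyl-2,3,4,4a,6,7-hexahydronaphthalene-1,5-dione
Conditions: SOCl2, pyridine, CH2Cl2, 0 °C
Reagents that add atoms: none
Why: Dehydration through the chlorosulfite (anti elimination of the tertiary C5 hydroxyl with a C6 hydrogen, the only β-hydrogen available) gives the conjugated C4 ketone/C5=C6 enone and erases the C5 carbinol centre.

Step 5
Reactants: 7 (S)-4a-methyl-2,3,4,4a,6,7-hexahydronaphthalene-1,5-dione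
Product: 8 (4aS,8aR)-4a-methyloctahydronaphthalene-1,5-dione (trans-fused)
Conditions: H2 (1 atm), 10 % Pd/C, EtOAc, rt
Reagents that add atoms: none
Why: Heterogeneous catalytic hydrogenation adds H2 syn to the α face of the C5=C6 bond, opposite the pseudoaxial C10 methyl (as with steroidal 5-enes), which sets the trans ring fusion (5α-H) while ring B carries no other substituent.

Step 6
Reactants: 8 (4aS,8aR)-4a-methyloctahydronaphthalene-1,5-dione
Product: 9 (4a'S,8a'R)-4a'-methyloctahydro-5'H-spiro[1,3-dioxolane-2,1'-naphthalen]-5'-one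
Conditions: Me3SiOCH2CH2OSiMe3 (1.1 equiv), Me3SiOTf (5 mol %), CH2Cl2, −78 → −40 °C
Reagents that add atoms: 1,2-bis(trimethylsilyloxy)ethane, C[Si](C)(C)OCCO[Si](C)(C)C
Why: Kinetic ketalization at low temperature masks the less hindered C4 carbonyl (the C9 carbonyl sits next to the quaternary C10) without acid-catalysed enolization toward C5.

Step 7
Reactants: 9 (4a'S,8a'R)-4a'-methyloctahydro-5'H-spiro[1,3-dioxolane-2,1'-naphthalen]-5'-one
Product: 10 (4a'S,8a'R)-4a'-methyl-5'-methylideneoctahydro-2'H-spiro[1,3-dioxolane-2,1'-naphthalene]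
Conditions: Ph3PCH3Br, KOt-Bu, toluene, 90 °C
Reagents that add atoms: methyltriphenylphosphonium bromide, C[P+](c1ccccc1)(c1ccccc1)c1ccccc1.[Br-]
Why: Wittig methylenation of the remaining α-quaternary C9 ketone installs the carbon that becomes the C9 methyl; the ketal and the no longer enolizable C5 centre are inert to the ylide.

Step 8
Reactants: 10 (4a'S,8a'R)-4a'-methyl-5'-methylideneoctahydro-2'H-spiro[1,3-dioxolane-2,1'-naphthalene]
Product: 11 (4a'S,8a'R)-4a'-methyl-5'-methylideneoctahydro-2'H-spiro[1,3-dioxolane-2,1'-naphthalen]-6'-ol (C6' epimers)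
Conditions: SeO2 (0.3 equiv), t-BuOOH (2 equiv), CH2Cl2, rt
Reagents that add atoms: selenium dioxide, O=[Se]=O (oxygen donor); tert-butyl hydroperoxide, CC(C)(C)OO (terminal oxidant)
Why: Allylic oxidation (ene reaction with SeO2, then 2,3-sigmatropic shift) of the 1,1-disubstituted alkene can only occur at C8, because the other allylic carbon C10 is quaternary.

Step 9
Reactants: 11 (4a'S,8a'R)-4a'-methyl-5'-methylideneoctahydro-2'H-spiro[1,3-dioxolane-2,1'-naphthalen]-6'-ol
Product: 12 (4a'S,8a'R)-4a'-methyl-5'-methylidenehexahydro-2'H-spiro[1,3-dioxolane-2,1'-naphthalen]-6'(5'H)-one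
Conditions: MnO2 (excess), CH2Cl2, rt
Reagents that add atoms: none
Why: Selective oxidation of the allylic alcohol gives the exocyclic α-methylene ketone, the acceptor needed for regiospecific enolate generation.

Step 10
Reactants: 13 methyl 3-formyl-4-hydroxybenzoate
Product: 14 methyl 3-formyl-4-(methoxymethoxy)benzoate
Conditions: MOMCl, i-Pr2NEt, CH2Cl2, 0 °C → rt
Reagents that add atoms: chloromethyl methyl ether, COCCl
Why: O-Alkylation of the phenol gives a methoxymethyl ether that tolerates the hydride, radical and ketal-hydrolysis steps and cannot migrate to the later benzylic alkoxide.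

Step 11
Reactants: 12 (4a'S,8a'R)-4a'-methyl-5'-methylidenehexahydro-2'H-spiro[1,3-dioxolane-2,1'-naphthalen]-6'(5'H)-one; 14 methyl 3-formyl-4-(methoxymethoxy)benzoate
Product: 15 methyl 3-{hydroxy[(4a'S,5'R,8a'R)-4a',5'-dimethyl-6'-oxooctahydro-2'H-spiro[1,3-dioxolane-2,1'-naphthalen]-5'-yl]methyl}-4-(methoxymethoxy)benzoate (carbinol epimers)
Conditions: LiBH(s-Bu)3 (1.05 equiv), THF, −78 °C; then 14, −78 → −40 °C; aq NH4Cl
Reagents that add atoms: none
Why: Reductive aldol reaction in which 1,4-hydride addition to the unhindered exocyclic CH2 turns it into the C9 methyl and gives only the C8–C9 enolate, which adds to aldehyde 14 from the α face, anti to the axial C10 methyl, creating the quaternary C9 with methyl β and the carbinol carbon C11 α (C11 configuration is not controlled and not needed).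

Step 12
Reactants: 15 methyl 3-{hydroxy[(4a'S,5'R,8a'R)-4a',5'-dimethyl-6'-oxooctahydro-2'H-spiro[1,3-dioxolane-2,1'-naphthalen]-5'-yl]methyl}-4-(methoxymethoxy)benzoate
Product: 16 methyl 3-{hydroxy[(4a'S,5'R,8a'R)-4a',5'-dimethyl-6'-methylideneoctahydro-2'H-spiro[1,3-dioxolane-2,1'-naphthalen]-5'-yl]methyl}-4-(methoxymethoxy)benzoate
Conditions: Zn, CH2Br2, TiCl4 (pre-formed reagent, 3 equiv), THF–CH2Cl2, 0 °C → rt
Reagents that add atoms: dibromomethane, BrCBr
Why: Carbonyl methylenation with the non-basic zinc–titanium methylene reagent converts the congested C8 ketone into the exocyclic alkene without a free aldolate (no retro-aldol) and without attack on the ester.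

Step 13
Reactants: 16 methyl 3-{hydroxy[(4a'S,5'R,8a'R)-4a',5'-dimethyl-6'-methylideneoctahydro-2'H-spiro[1,3-dioxolane-2,1'-naphthalen]-5'-yl]methyl}-4-(methoxymethoxy)benzoate
Product: 17 methyl 3-{hydroxy[(4a'S,5'R,6'S,8a'R)-4a',5',6'-trimethyloctahydro-2'H-spiro[1,3-dioxolane-2,1'-naphthalen]-5'-yl]methyl}-4-(methoxymethoxy)benzoate
Conditions: H2 (1 atm), [Ir(cod)(PCy3)(py)]PF6 (5 mol %), CH2Cl2, rt
Reagents that add atoms: none
Why: Hydroxyl-directed homogeneous hydrogenation in which the cationic iridium catalyst binds the C11 hydroxyl, held on the α face by the axial C9–C11 bond, and delivers H2 to that face of C8=CH2, so the new methyl is β (8S) although this places it syn-diaxial to the C10 methyl.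

Step 14
Reactants: 17 methyl 3-{hydroxy[(4a'S,5'R,6'S,8a'R)-4a',5',6'-trimethyloctahydro-2'H-spiro[1,3-dioxolane-2,1'-naphthalen]-5'-yl]methyl}-4-(methoxymethoxy)benzoate
Product: 18 O-{[5-(methoxycarbonyl)-2-(methoxymethoxy)phenyl][(4a'S,5'R,6'S,8a'R)-4a',5',6'-trimethyloctahydro-2'H-spiro[1,3-dioxolane-2,1'-naphthalen]-5'-yl]methyl} S-methyl carbonodithioate
Conditions: NaH, CS2, THF, 0 °C → rt; then MeI
Reagents that add atoms: carbon disulfide, S=C=S; iodomethane, CI
Why: Xanthate formation (alkoxide, CS2, S-methylation) activates the neopentyl benzylic alcohol for radical deoxygenation; elimination is impossible because C9 is quaternary.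

Step 15
Reactants: 18 O-{[5-(methoxycarbonyl)-2-(methoxymethoxy)phenyl][(4a'S,5'R,6'S,8a'R)-4a',5',6'-trimethyloctahydro-2'H-spiro[1,3-dioxolane-2,1'-naphthalen]-5'-yl]methyl} S-methyl carbonodithioate
Product: 19 methyl 4-(methoxymethoxy)-3-{[(4a'S,5'R,6'S,8a'R)-4a',5',6'-trimethyloctahydro-2'H-spiro[1,3-dioxolane-2,1'-naphthalen]-5'-yl]methyl}benzoate
Conditions: Bu3SnH, AIBN (cat.), toluene, 110 °C
Reagents that add atoms: none
Why: Barton–McCombie deoxygenation, in which the stannyl radical adds to the thiocarbonyl, the C11–O bond fragments to a benzylic radical and hydrogen transfer from Bu3SnH leaves the CH2 link, with no cationic intermediate that could trigger 1,2-shifts at the quaternary C9.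

Step 16
Reactants: 19 methyl 4-(methoxymethoxy)-3-{[(4a'S,5'R,6'S,8a'R)-4a',5',6'-trimethyloctahydro-2'H-spiro[1,3-dioxolane-2,1'-naphthalen]-5'-yl]methyl}benzoate
Product: 20 methyl 4-(methoxymethoxy)-3-{[(1R,2S,4aR,8aS)-1,2,8a-trimethyl-5-oxodecahydronaphthalen-1-yl]methyl}benzoate
Conditions: PPTS (cat.), acetone–H2O (10:1), 40 °C
Reagents that add atoms: water, O
Why: Mild acid-catalysed hydrolysis of the dioxolane frees the C4 ketone while the aryl methoxymethyl ether survives and enolization toward the now thermodynamically fragile C5 centre is kept to a minimum.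

Step 17
Reactants: 20 methyl 4-(methoxymethoxy)-3-{[(1R,2S,4aR,8aS)-1,2,8a-trimethyl-5-oxodecahydronaphthalen-1-yl]methyl}benzoate
Product: 21 methyl 4-(methoxymethoxy)-3-{[(1R,2S,4aS,8aS)-1,2,8a-trimethyl-5-methylidenedecahydronaphthalen-1-yl]methyl}benzoate
Conditions: Zn, CH2Br2, TiCl4 (pre-formed reagent), THF–CH2Cl2, 0 °C → rt
Reagents that add atoms: dibromomethane, BrCBr
Why: Non-basic zinc–titanium carbonyl methylenation converts the C4 ketone into the exocyclic methylene without enolization, so the epimerizable C5 centre next to the carbonyl is kept and the ester is untouched.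

Step 18
Reactants: 21 methyl 4-(methoxymethoxy)-3-{[(1R,2S,4aS,8aS)-1,2,8a-trimethyl-5-methylidenedecahydronaphthalen-1-yl]methyl}benzoate
Product: 22 methyl 4-hydroxy-3-{[(1R,2S,4aS,8aS)-1,2,8a-trimethyl-5-methylidenedecahydronaphthalen-1-yl]methyl}benzoate
Conditions: ZnBr2, n-PrSH, CH2Cl2, 0 °C
Reagents that add atoms: none
Why: Lewis-acid-assisted thiolysis of the aryl methoxymethyl acetal at 0 °C releases the phenol without protonating the 1,1-disubstituted alkene or touching the methyl ester.

**Compound list**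

1 | 2-methylcyclohexane-1,3-dione | CC1C(=O)CCCC1=O | starting material
2 | acrolein (prop-2-enal) | C=CC=O | starting material
3 | 2-methyl-2-(3-oxopropyl)cyclohexane-1,3-dione | CC1(CCC=O)C(=O)CCCC1=O | intermediate
4 | (3aS,7aR)-7a-hydroxy-3a-methylhexahydro-1H-indene-1,4(2H)-dione | O=C1CC[C@@]2(C)[C@]1(O)CCCC2=O | intermediate
5 | (4aS,8aR)-8a-hydroxy-4a-methyl-2-(trimethylsilyl)octahydronaphthalene-1,5-dione (C2 epimers, not isolated) | O=C1C([Si](C)(C)C)CC[C@@]2(C)[C@]1(O)CCCC2=O | intermediate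
6 | (4aS,8aR)-8a-hydroxy-4a-methyloctahydronaphthalene-1,5-dione | O=C1CCC[C@@]2(C)[C@]1(O)CCCC2=O | intermediate
7 | (S)-4a-methyl-2,3,4,4a,6,7-hexahydronaphthalene-1,5-dione | O=C1CCC[C@@]2(C)C1=CCCC2=O | intermediate
8 | (4aS,8aR)-4a-methyloctahydronaphthalene-1,5-dione (trans-fused) | O=C1CCC[C@@]2(C)[C@H]1CCCC2=O | intermediate
9 | (4a'S,8a'R)-4a'-methyloctahydro-5'H-spiro[1,3-dioxolane-2,1'-naphthalen]-5'-one | O1CCOC12CCC[C@@]3(C)[C@H]2CCCC3=O | intermediate
10 | (4a'S,8a'R)-4a'-methyl-5'-methylideneoctahydro-2'H-spiro[1,3-dioxolane-2,1'-naphthalene] | O1CCOC12CCC[C@@]3(C)[C@H]2CCCC3=C | intermediate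
11 | (4a'S,8a'R)-4a'-methyl-5'-methylideneoctahydro-2'H-spiro[1,3-dioxolane-2,1'-naphthalen]-6'-ol (C6' epimers) | O1CCOC12CCC[C@@]3(C)[C@H]2CCC(O)C3=C | intermediate
12 | (4a'S,8a'R)-4a'-methyl-5'-methylidenehexahydro-2'H-spiro[1,3-dioxolane-2,1'-naphthalen]-6'(5'H)-one | O1CCOC12CCC[C@@]3(C)[C@H]2CCC(=O)C3=C | intermediate
13 | methyl 3-formyl-4-hydroxybenzoate | COC(=O)c1ccc(O)c(C=O)c1 | starting material
14 | methyl 3-formyl-4-(methoxymethoxy)benzoate | COCOc1ccc(C(=O)OC)cc1C=O | intermediate
15 | methyl 3-{hydroxy[(4a'S,5'R,8a'R)-4a',5'-dimethyl-6'-oxooctahydro-2'H-spiro[1,3-dioxolane-2,1'-naphthalen]-5'-yl]methyl}-4-(methoxymethoxy)benzoate (carbinol epimers) | O1CCOC12CCC[C@@]3(C)[C@H]2CCC(=O)[C@@]3(C)C(O)c1cc(C(=O)OC)ccc1OCOC | intermediate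
16 | methyl 3-{hydroxy[(4a'S,5'R,8a'R)-4a',5'-dimethyl-6'-methylideneoctahydro-2'H-spiro[1,3-dioxolane-2,1'-naphthalen]-5'-yl]methyl}-4-(methoxymethoxy)benzoate | O1CCOC12CCC[C@@]3(C)[C@H]2CCC(=C)[C@@]3(C)C(O)c1cc(C(=O)OC)ccc1OCOC | intermediate
17 | methyl 3-{hydroxy[(4a'S,5'R,6'S,8a'R)-4a',5',6'-trimethyloctahydro-2'H-spiro[1,3-dioxolane-2,1'-naphthalen]-5'-yl]methyl}-4-(methoxymethoxy)benzoate | O1CCOC12CCC[C@@]3(C)[C@H]2CC[C@H](C)[C@@]3(C)C(O)c1cc(C(=O)OC)ccc1OCOC | intermediate
18 | O-{[5-(methoxycarbonyl)-2-(methoxymethoxy)phenyl][(4a'S,5'R,6'S,8a'R)-4a',5',6'-trimethyloctahydro-2'H-spiro[1,3-dioxolane-2,1'-naphthalen]-5'-yl]methyl} S-methyl carbonodithioate | O1CCOC12CCC[C@@]3(C)[C@H]2CC[C@H](C)[C@@]3(C)C(OC(=S)SC)c1cc(C(=O)OC)ccc1OCOC | intermediate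
19 | methyl 4-(methoxymethoxy)-3-{[(4a'S,5'R,6'S,8a'R)-4a',5',6'-trimethyloctahydro-2'H-spiro[1,3-dioxolane-2,1'-naphthalen]-5'-yl]methyl}benzoate | O1CCOC12CCC[C@@]3(C)[C@H]2CC[C@H](C)[C@@]3(C)Cc1cc(C(=O)OC)ccc1OCOC | intermediate
20 | methyl 4-(methoxymethoxy)-3-{[(1R,2S,4aR,8aS)-1,2,8a-trimethyl-5-oxodecahydronaphthalen-1-yl]methyl}benzoate | O=C1CCC[C@@]2(C)[C@H]1CC[C@H](C)[C@@]2(C)Cc1cc(C(=O)OC)ccc1OCOC | intermediate
21 | methyl 4-(methoxymethoxy)-3-{[(1R,2S,4aS,8aS)-1,2,8a-trimethyl-5-methylidenedecahydronaphthalen-1-yl]methyl}benzoate | C=C1CCC[C@@]2(C)[C@H]1CC[C@H](C)[C@@]2(C)Cc1cc(C(=O)OC)ccc1OCOC | intermediate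
22 | methyl 4-hydroxy-3-{[(1R,2S,4aS,8aS)-1,2,8a-trimethyl-5-methylidenedecahydronaphthalen-1-yl]methyl}benzoate | C=C1CCC[C@@]2(C)[C@H]1CC[C@H](C)[C@@]2(C)Cc1cc(C(=O)OC)ccc1O | target

**Step count**

Total step count: 18. Longest linear sequence: 17 (steps 1–9 and 11–18; step 10 is the one-step side branch to 14).

**Steps most likely to fail**

Step 3. Homologation may occur at the C9 carbonyl, which is a cyclohexanone and intrinsically the more reactive ketone, instead of at the chelated C4; loss of this chemoselectivity would expand ring B. The fallback sets out from 4 and turns the higher reactivity of C9 to use. Wittig methylenation (Ph3PCH3Br, KOt-Bu, excess; the C5 alkoxide shields C4) should give (3aR,7aR)-7a-hydroxy-3a-methyl-4-methylideneoctahydro-1H-inden-1-one F1. Its single ketone is homologated (Me3SiCHN2, BF3·OEt2, −78 °C) through (4aR,8aR)-8a-hydroxy-4a-methyl-5-methylidene-2-(trimethylsilyl)octahydronaphthalen-1(2H)-one F2 (not isolated) to (4aR,8aR)-8a-hydroxy-4a-methyl-5-methylideneoctahydronaphthalen-1(2H)-one F3. Dehydration (SOCl2, pyridine) gives (4aR)-4a-methyl-5-methylidene-3,4,4a,5,6,7-hexahydronaphthalen-1(2H)-one F4. Dissolving-metal conjugate reduction (Li, NH3, THF, −78 °C; NH4Cl), which leaves the isolated alkene alone and protonates the enolate at C5 from the α face, gives (4aS,8aR)-4a-methyl-5-methylideneoctahydronaphthalen-1(2H)-one F5. Ketalization as in step 6 comes back to the route at 10.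

Step 11. The aldol addition at the fully substituted enolate carbon C9, next to the quaternary C10, may be slow or reversible, so that proton transfer or retro-aldol returns the C9–H ketone. The fallback sets out from 12. Conjugate reduction followed by Me3SiCl trapping gives trimethyl{[(4a'S,8a'R)-4a',5'-dimethyl-3',4',4a',7',8',8a'-hexahydro-2'H-spiro[1,3-dioxolane-2,1'-naphthalen]-6'-yl]oxy}silane F6. A Mukaiyama aldol reaction of this isolated silyl enol ether with 14 (Sc(OTf)3 cat., CH2Cl2, −78 °C) is made irreversible by silyl transfer and gives methyl 3-{[(4a'S,5'R,8a'R)-4a',5'-dimethyl-6'-oxooctahydro-2'H-spiro[1,3-dioxolane-2,1'-naphthalen]-5'-yl][(trimethylsilyl)oxy]methyl}-4-(methoxymethoxy)benzoate F7 (not isolated). Dilute acid work-up removes the silyl group and comes back at 15.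

Step 12. The titanium aldolate formed from the free hydroxyl may fragment by retro-aldol, or the congested C8 carbonyl may fail to react; the Lewis-acidic medium may also erode the acetal groups. The fallback sets out from 15. Silylation (Et3SiOTf, 2,6-lutidine) gives methyl 3-{[(4a'S,5'R,8a'R)-4a',5'-dimethyl-6'-oxooctahydro-2'H-spiro[1,3-dioxolane-2,1'-naphthalen]-5'-yl][(triethylsilyl)oxy]methyl}-4-(methoxymethoxy)benzoate F8. Wittig methylenation (Ph3PCH3Br, KOt-Bu, toluene, 60 °C), now free of any alkoxide, gives methyl 3-{[(4a'S,5'R,8a'R)-4a',5'-dimethyl-6'-methylideneoctahydro-2'H-spiro[1,3-dioxolane-2,1'-naphthalen]-5'-yl][(triethylsilyl)oxy]methyl}-4-(methoxymethoxy)benzoate F9. Bu4NF in THF removes the silyl group and comes back at 16.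

Further compounds

F1 | step 3 | (3aR,7aR)-7a-hydroxy-3a-methyl-4-methylideneoctahydro-1H-inden-1-one | O=C1CC[C@@]2(C)[C@]1(O)CCCC2=C
F2 | step 3 | (4aR,8aR)-8a-hydroxy-4a-methyl-5-methylidene-2-(trimethylsilyl)octahydronaphthalen-1(2H)-one (C2 epimers, not isolated) | O=C1C([Si](C)(C)C)CC[C@@]2(C)[C@]1(O)CCCC2=C
F3 | step 3 | (4aR,8aR)-8a-hydroxy-4a-methyl-5-methylideneoctahydronaphthalen-1(2H)-one | O=C1CCC[C@@]2(C)[C@]1(O)CCCC2=C
F4 | step 3 | (4aR)-4a-methyl-5-methylidene-3,4,4a,5,6,7-hexahydronaphthalen-1(2H)-one | O=C1CCC[C@@]2(C)C1=CCCC2=C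
F5 | step 3 | (4aS,8aR)-4a-methyl-5-methylideneoctahydronaphthalen-1(2H)-one | O=C1CCC[C@@]2(C)[C@H]1CCCC2=C
F6 | step 11 | trimethyl{[(4a'S,8a'R)-4a',5'-dimethyl-3',4',4a',7',8',8a'-hexahydro-2'H-spiro[1,3-dioxolane-2,1'-naphthalen]-6'-yl]oxy}silane | O1CCOC12CCC[C@@]3(C)[C@H]2CCC(O[Si](C)(C)C)=C3C
F7 | step 11 | methyl 3-{[(4a'S,5'R,8a'R)-4a',5'-dimethyl-6'-oxooctahydro-2'H-spiro[1,3-dioxolane-2,1'-naphthalen]-5'-yl][(trimethylsilyl)oxy]methyl}-4-(methoxymethoxy)benzoate (not isolated) | O1CCOC12CCC[C@@]3(C)[C@H]2CCC(=O)[C@@]3(C)C(O[Si](C)(C)C)c1cc(C(=O)OC)ccc1OCOC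
F8 | step 12 | methyl 3-{[(4a'S,5'R,8a'R)-4a',5'-dimethyl-6'-oxooctahydro-2'H-spiro[1,3-dioxolane-2,1'-naphthalen]-5'-yl][(triethylsilyl)oxy]methyl}-4-(methoxymethoxy)benzoate | O1CCOC12CCC[C@@]3(C)[C@H]2CCC(=O)[C@@]3(C)C(O[Si](CC)(CC)CC)c1cc(C(=O)OC)ccc1OCOC
F9 | step 12 | methyl 3-{[(4a'S,5'R,8a'R)-4a',5'-dimethyl-6'-methylideneoctahydro-2'H-spiro[1,3-dioxolane-2,1'-naphthalen]-5'-yl][(triethylsilyl)oxy]methyl}-4-(methoxymethoxy)benzoate | O1CCOC12CCC[C@@]3(C)[C@H]2CCC(=C)[C@@]3(C)C(O[Si](CC)(CC)CC)c1cc(C(=O)OC)ccc1OCOC
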